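How much target a flask makes per hour is the question here. The new flask holds 0.13 M of starting material, as Thursday's did, but the 0.0650 M of second substrate of Sunday's and Monday's. The proposal is that enzyme takes up starting material into complex A, which gives target, and second substrate into complex B, which gives second product, while two complex B can join into the resting dimer.

| setting | Sunday's | Monday's | Thursday's | flask |
|---|---|---|---|---|
| starting material | 0.18 M | 0.29 M | 0.13 M | 0.13 M |
| second substrate | 0.065 M | 0.065 M | 0.033 M | 0.0650 M |
| enzyme | 26 µM | 26 µM | 26 µM | 26 µM |
| remark | run made earlier | run made earlier | run made earlier |  |

- Sunday's (time / h: target / %, starting material / %): 6.00: 4, 100; 12.0: 1, 100; 20.0: 2, 99; 25.0: 2, 92; 30.0: 8, 93; 40.0: 10, 94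
- Monday's (time / h: target / %, starting material / %): 2.50: 1, 98; 8.00: 0, 102; 12.0: 2, 98; 20.0: 6, 97; 30.0: 6, 95; 40.0: 7, 90
- Thursday's (time / h: target / %, starting material / %): 3.00: 0, 96; 5.00: 1, 96; 10.0: 3, 100; 20.0: 8, 94; 40.0: 17, 81

(scatter of a reading: 2 percentage points)

- steps that have been proposed: starting material + enzyme <-> complex A; complex A -> enzyme + target; second substrate + enzyme <-> complex B; complex B -> enzyme + second product; 2 complex B <-> resting dimer

- apparent order in second substrate when 5.0% of the starting material are converted (percent change of the rate of making target for one percent more second substrate charged)
- factor on the rate of making target when 5.0% of the starting material are converted if second substrate is charged twice over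

Two of us read these runs differently. The forecast works in absolute rates and takes the order in starting material to be near 0.5, an order it calls noisy. Its starting point is this: “Thursday has the least starting material and half the second substrate, yet it is the fastest.” It gives an order of −0.6 in second substrate and a doubling factor of 0.65.

My own reckoning differs, and it gives another number. I take the rate to be first order in starting material (pseudo-first-order); then the percent of target at a given hour doesn't depend on the charge of starting material. Sunday's 10% and Monday's 7% after 40.0 h differ by about what a scatter of 2 percentage points on each reading gives, so I average them to 8.50%. Thursday's reading at that same hour is 17%. Dividing one by the other compares average rates, and time drops out, leaving a ratio of 2.00. Set against the ratio of the second substrate charges, this gives −1.02, a reading with its scatter. This is the same-hour order: the logarithm of the ratio of target percents at equal hours, over the logarithm of the ratio of the second substrate charges that gave them, taken in the same direction. Doubling the charge then multiplies the rate by 0.493.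

The simulation gives an order of −0.97 and a factor of 0.507, so the percent reading stands nearer than the forecast.

    starting material + enzyme ⇌ complex A (K = 17.0 L mol⁻¹, k = 27000 L mol⁻¹ h⁻¹)
    complex A → enzyme + target (k = 360 h⁻¹)
    second substrate + enzyme ⇌ complex B (K = 400 L mol⁻¹, k = 3.90 × 10⁵ L mol⁻¹ h⁻¹)
    complex B → enzyme + second product (k = 61.0 h⁻¹)
    2 complex B ⇌ resting dimer (K = 1.30 × 10⁵ L mol⁻¹, k = 76000 L mol⁻¹ h⁻¹)

The largest single effect on this order is the passing of second substrate and enzyme into complex B, both ways. In the simulated run with that step taken away the order is 0, and the forecast's −0.6 stands between that order and this flask's. Used on Thursday's run, the same-hour order takes the flask's 2.68% of target after 15.0 h, scaled to 20.0 h and to Thursday's 0.033 M of second substrate, to 7.13%, and Thursday's reading there is 8%.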